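## Structural features

The target is a tetracycle. A 5,6-dimethyl-2-pyranone is fused through its C3–C4 bond to a dihydropyran whose ring oxygen ends at a hemiketal carbon; this dihydropyran is trans-fused to a cycloheptane, which shares a C–C bond with a 5,5-dimethylcyclopent-2-enone. The seven-membered ring carbons are lettered here C-a (hemiketal carbon), C-b (CHOH), C-c (ketone), C-d (tertiary carbinol, ring fusion), C-e (enone β-carbon, ring fusion), C-f (CHCH3) and C-g (CH carrying the CH2 link to the pyranone). Five stereocentres sit on this ring: C-f, C-g, C-a and C-b are contiguous, and C-d is separated from C-b only by the C-c carbonyl. Fragile elements are the hemiketal (ring–chain tautomerism), the α-ketol array C-b/C-c/C-d (enolisation, α-ketol shift, retro-aldol of the β-hydroxy enone) and the hydrogen at C-f, which is γ to the enone. The real difficulty is to place four contiguous, differently oxidised carbons (C-a to C-d) with defined configuration on a seven-membered ring, and to tell the two secondary oxygens at C-b and C-c apart. C-g and C-a hang on a latent ketone and can equilibrate, so only C-b, C-d and C-f must be carried through. The key step exploits the position of C-g between C-f and the latent ketone C-a: this is where a diazoacetate carbon lands when it inserts beside a cyclohexanone carbonyl, and the carboxyl it brings makes C-g the one carbon to which the CH2–pyranone arm can be joined.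

## Logic of the disconnections

**23 ⇒ 22 ⇒ 21 ⇒ 20.** No skeletal bond is cut. The silyl ether at C-b is removed last, the C-c ketone is traced back to a carbinol, and the C-c/C-d oxygens are tied in an isopropylidene ketal. C-b and C-c are both secondary carbinol positions and only one may be oxidised; the silyl ether and the ketal keep them distinct and also block retro-aldol and α-ketol chemistry earlier on. The forward steps must hydrolyse the ketal without losing the silyl ether and oxidise a 1,2-diol to the ketol without glycol cleavage.

**20 ⇒ 19 + 17.** The bond from the exocyclic CH2 to the pyranone C-3 and the C–O bond of the hemiketal are cut. This removes two rings and the heteroaromatic unit at once and leaves an α-methylene ketone. The forward step is a conjugate addition followed by hemiketal closure; C-g and C-a are formed under equilibrium control and must settle in the trans-fused arrangement.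

**19 ⇒ 18 ⇒ 16 ⇒ 15.** The exocyclic C=CH2 is traced to an aminomethyl group and a carboxyl on C-g, and then the C-g–CH2 bond is cut. The carboxyl makes C-g the only strongly acidic carbon, so the one-carbon arm enters there and not at C-b. The forward steps need a Mannich reaction at a hindered β-keto ester carbon and a neutral removal of the ester that triggers loss of CO2 and amine.

**15 ⇒ 12 + 14 (key).** The bonds C-f–C-g and C-g–C-a are cut, which contracts the cycloheptanone to a cyclohexanone. The seven-membered ring problem becomes a six-membered one in which C-b, C-c, C-d and C-f are already in place. The forward step demands attack at the saturated ketone only, migration of C-f and not C-b, and retention at C-f.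

**12 ⇒ 11 ⇒ 10 ⇒ 9.** Functional-group changes only: the C-a ketone comes from a silyl-protected carbinol and the enone from the saturated cyclopentanone. The ketone is unveiled last because in 12 the C-f hydrogen is vinylogously activated. The desaturation is regiospecific because the ketone has only one α-CH2.

**9 ⇒ 8 ⇒ 7.** The C-c–C-d bond is cut (pinacol), which opens the six-membered ring to an aldehyde and a ring ketone. The bicycle becomes a chain on a purchased five-membered ring. The forward step must give the cis-diol, with C-d set by the existing centre C-e and C-c trans to the silyloxy group at C-b.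

**7 ⇒ 6 ⇒ 4 + 5.** The C-a–C-b bond is cut (aldol) into two aldehydes. This brings in C-b and C-c with the silyl ether already on C-b. The forward step needs catalyst control at C-b and a clean donor/acceptor assignment.

**4 ⇒ 2 + 3, and 2 ⇒ 1.** The C-e–C-f bond is cut (Michael addition) and the enedione is traced to the saturated dione. All carbons then come from three simple commercial compounds. The forward step must be enantioselective, since C-e later dictates C-d.

**14 ⇒ 13.** The diazo group is traced to a bromide; this is a standard reagent preparation.

## Other disconnections considered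

**Alternative 1:** The cut removes the ring-fusion bond C-d–C-e and both bonds from the enone carbonyl to its neighbours, opening both carbocycles to the allene-yne A2. In the forward step [Rh(CO)2Cl]2 (monovalent rhodium) under carbon monoxide would join the terminal alkyne, CO and the distal, dimethyl-substituted allene bond to give dienone A1.
- In its favour: two rings and three C–C bonds are formed in one catalytic step, and the gem-dimethyl enone arrives complete.
- Against it here: A1 has no oxygen at C-b, C-c or C-d, and C-d is an sp2 carbon. Three late oxidations would be needed, the C-c/C-d diol would have to be set relative to a remote methyl group, and the one-carbon arm would have to be directed to C-g although two α-CH2 groups flank the masked ketone.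
- Comparison: on ring-forming economy this plan is the better one. On oxidation pattern and stereocontrol the chosen plan is stronger, because 12 carries C-b, C-c and C-d with fixed configuration before the ring is enlarged and the ester of 15 directs the arm to C-g. Once the late oxidations are counted, the step count should be no lower.

**Alternative 2:** The cut runs through C-d–C-e and C-f–C-g. Triethylamine would expel acetate from acetoxypyranone A4, and the 3-oxidopyrylium would add across the tethered (E)-propenyl group to give the oxa-bridged cycloadduct A3.
- In its favour: the seven-membered ring, the C-a ketone, the oxygen on C-d (as the bridge) and a CH2O carbon on C-g are all delivered at once, and the alkene geometry is translated into the C-f/C-g relationship.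
- A point where it is the better plan: the one-carbon arm is already part of the skeleton, whereas the chosen route excises the carboxyl carbon of 15 and brings the CH2 from an iminium salt.
- Against it here: C-g is formed as a fully substituted C–O bridgehead that must be reduced to C–H by opening the ether bridge. The C-b=C-c enone must be turned into a C-b carbinol and a C-c ketone. The cyclopentane needs two further oxidation-level changes. A4 requires a multistep furan-based synthesis, with one tether stereocentre as the only control over facial selectivity.
- Comparison: the cycloaddition builds more skeleton per step than the diazo insertion. The chosen route has its oxygenation in place earlier and is expected to be shorter overall.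

**Alternative 3:** The cut runs through C-g–C-a and C-b–C-c: dichloroketene A7 would add across the silyl enol ether A6 to give dichlorocyclobutanone A5. Later fragmentation of the C-g–C-c bond would enlarge the five-membered ring by two carbons.
- In its favour: the regiochemistry follows from the polarity of the enol ether, and the cycloaddition is as dependable as the diazo insertion.
- A point where it is the better plan: C-c arrives at the ketone level, whereas the chosen route needs a late oxidation at C-c.
- Against it here: C-b arrives as CCl2 between two carbonyls. Turning it into one secondary carbinol of defined configuration passes through an enolisable 2-substituted 1,3-diketone, where neither the configuration at C-b nor the distinction between the C-a and C-c carbonyls is secured. The arm at C-g is still missing, and A6 with its tertiary silyloxy centre is itself a multistep target.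
- Comparison: the key steps are equal in mechanistic reliability. The chosen route keeps C-b as a configurationally defined silyl ether next to a single carbonyl throughout and should need fewer corrective steps.

Key step: step 11

Remarks on the chemistry, one line each:
- Carbon count: a four-carbon enal as the source of C-f would leave a CH2 between C-f and C-a and end in a seven-membered acyloin; the six-membered ketone 12 needs a three-carbon aldehyde, so 3 is used, with the dione in its dehydro form 2 as acceptor.
- The diazo ester is used as its allyl ester so that the carboxyl can be removed under neutral conditions; the carboxyl carbon directs bond formation to C-g and is then lost as CO2, the CH2 arm coming from an iminium salt.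
- Assumption: C-g and C-a equilibrate (enolisation of the ring-opened ketone, ring–chain tautomerism) to the trans-fused arrangement with axial hydroxyl shown by 23; the carbinol centre C-a of 6–11 is drawn as the catalyst-controlled anti-aldol epimer and is immaterial.

## Route

**Step 1**
Reactants: 1 2,2-dimethylcyclopentane-1,3-dione
Product: 2 2,2-dimethylcyclopent-4-ene-1,3-dione
Conditions: CuBr2 (2.2 equiv), MeOH, reflux
Reagents that add atoms: none
Why: α-Bromination by CuBr2 and loss of HBr in the same pot (dehydrogenation of a 2,2-disubstituted cyclopentane-1,3-dione); the quaternary carbon between the carbonyls leaves only the C4–C5 bond for desaturation.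

**Step 2**
Reactants: 2 2,2-dimethylcyclopent-4-ene-1,3-dione; 3 propanal
Product: 4 (2S)-2-[(1R)-3,3-dimethyl-2,4-dioxocyclopentyl]propanal
Conditions: (R)-α,α-diphenylprolinol trimethylsilyl ether (10 mol%), PhCO2H (10 mol%), CH2Cl2, 0 °C
Reagents that add atoms: none
Why: Enamine-catalysed Michael addition of an aldehyde to a cyclic enedione. The bulky group of the R-configured catalyst shields one face of the E-enamine and should set S at C-f, and the open synclinal transition state with the ring hydrogen anti to the enamine double bond should place R at the ring carbon C-e; the two alkene carbons of 2 are equivalent, so there is no regiochemical issue.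

**Step 3**
Reactants: 4 (2S)-2-[(1R)-3,3-dimethyl-2,4-dioxocyclopentyl]propanal; 5 (tert-butyldimethylsilyloxy)acetaldehyde
Product: 6 (2S,3S,4S)-2-(tert-butyldimethylsilyloxy)-4-[(1R)-3,3-dimethyl-2,4-dioxocyclopentyl]-3-hydroxypentanal
Conditions: L-proline (20 mol%), DMF, 4 °C, 5 added by syringe pump
Reagents that add atoms: none
Why: Proline-catalysed direct cross-aldol: only the unbranched aldehyde 5 forms the enamine, and the α-branched aldehyde 4 acts as acceptor. The hydrogen-bonded chair-like transition state of L-proline fixes the enamine face and should give the anti-aldol with S at the silyloxy carbon C-b; the carbinol centre C-a is removed in step 9, so lower facial selectivity on the chiral acceptor would not matter.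

**Step 4**
Reactants: 6 β-hydroxy aldehyde
Product: 7 (2S,3S,4S)-2-(tert-butyldimethylsilyloxy)-4-[(1R)-3,3-dimethyl-2,4-dioxocyclopentyl]-3-(triethylsilyloxy)pentanal
Conditions: Et3SiOTf, 2,6-lutidine, CH2Cl2, −78 °C
Reagents that add atoms: triethylsilyl trifluoromethanesulfonate, CC[Si](CC)(CC)OS(=O)(=O)C(F)(F)F
Why: Low-temperature silylation with a non-nucleophilic base keeps the β-oxy aldehyde from eliminating or epimerising; the triethylsilyl ether can later be removed beside the TBS ether.

**Step 5**
Reactants: 7 bis-silyloxy keto aldehyde
Product: 8 (3aR,4S,5S,6R,7R,7aR)-6-(tert-butyldimethylsilyloxy)-7,7a-dihydroxy-1,1,4-trimethyl-5-(triethylsilyloxy)octahydro-2H-inden-2-one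
Conditions: SmI2 (2.5 equiv), t-BuOH, THF, −78 to −30 °C, neutral cold work-up
Reagents that add atoms: none
Why: Samarium diiodide ketyl–carbonyl (pinacol) cyclisation: the aldehyde is reduced first and its ketyl adds to the adjacent ring ketone in a six-membered closure. The chain on C-e reaches only one face of that ketone (cis ring fusion, C-d), the samarium-bridged dialkoxide gives the cis-diol (C-c), and the new carbinol ends up trans to the neighbouring silyloxy group, the arrangement normally preferred in such closures.

**Step 6**
Reactants: 8 cis-diol
Product: 9 (3aR,4S,5S,6R,7R,7aR)-6-(tert-butyldimethylsilyloxy)-7,7a-(isopropylidenedioxy)-1,1,4-trimethyl-5-(triethylsilyloxy)octahydro-2H-inden-2-one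
Conditions: 2-methoxypropene, PPTS (cat.), CH2Cl2, 0 °C
Reagents that add atoms: 2-methoxypropene, COC(C)=C
Why: Kinetic ketalisation of the cis-1,2-diol with an enol ether under mild acid; the cis-fused dioxolane forms readily, the silyl ethers survive, and the ketal shuts off retro-aldol opening of the β-hydroxy ketone.

**Step 7**
Reactants: 9 saturated ketone
Product: 10 (4S,5S,6R,7R,7aR)-6-(tert-butyldimethylsilyloxy)-7,7a-(isopropylidenedioxy)-1,1,4-trimethyl-5-(triethylsilyloxy)-1,4,5,6,7,7a-hexahydro-2H-inden-2-one
Conditions: LiN(iPr)2, THF, −78 °C; then PhS(Cl)=NtBu, −78 °C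
Reagents that add atoms: none
Why: One-pot dehydrogenation of a ketone through its lithium enolate and N-tert-butylbenzenesulfinimidoyl chloride (sulfoxide-type syn-elimination at low temperature); the ketone has hydrogens on only one α-carbon, so enolate and new double bond form regiospecifically.

**Step 8**
Reactants: 10 triethylsilyl ether
Product: 11 (4S,5S,6S,7R,7aR)-6-(tert-butyldimethylsilyloxy)-5-hydroxy-7,7a-(isopropylidenedioxy)-1,1,4-trimethyl-1,4,5,6,7,7a-hexahydro-2H-inden-2-one
Conditions: HF·pyridine, pyridine, THF, 0 °C
Reagents that add atoms: none
Why: Buffered HF·pyridine cleaves the triethylsilyl ether much faster than the hindered secondary TBS ether; ketal and enone are inert.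

**Step 9**
Reactants: 11 secondary alcohol
Product: 12 (4S,6R,7R,7aR)-6-(tert-butyldimethylsilyloxy)-7,7a-(isopropylidenedioxy)-1,1,4-trimethyl-4,6,7,7a-tetrahydro-1H-indene-2,5-dione
Conditions: Dess–Martin periodinane, NaHCO3, CH2Cl2, 0 °C; used at once
Reagents that add atoms: none
Why: Dess–Martin oxidation under neutral, buffered conditions; the ketone is unveiled last because the C-f hydrogen of 12 is α to the new ketone and γ to the enone and would enolise under base or acid.

**Step 10**
Reactants: 13 allyl bromoacetate
Product: 14 allyl diazoacetate
Conditions: TsNHNHTs, DBU, THF, 0 °C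
Reagents that add atoms: N,N'-bis(p-tolylsulfonyl)hydrazine, Cc1ccc(cc1)S(=O)(=O)NNS(=O)(=O)c1ccc(C)cc1
Why: N-Alkylation of the bis-sulfonylhydrazide by the bromoacetate and base-induced loss of two sulfinate ions gives the diazoacetate (sulfonylhydrazide route to diazo esters).

**Step 11**
Reactants: 12 hydrindenedione; 14 allyl diazoacetate
Product: 15 allyl (4R,5R,7R,8R,8aR)-7-(tert-butyldimethylsilyloxy)-8,8a-(isopropylidenedioxy)-1,1,4-trimethyl-2,6-dioxo-1,2,4,5,6,7,8,8a-octahydroazulene-5-carboxylate
Conditions: BF3·OEt2 (1.2 equiv), CH2Cl2, −20 to 0 °C
Reagents that add atoms: none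
Why: BF3 coordinates the saturated ketone of 12 and the nucleophilic diazo carbon of 14 adds to the carbonyl carbon C-a to give a β-boryloxy diazonium intermediate. The C-f–C-a bond, antiperiplanar to the departing nitrogen, then shifts to the diazonium carbon with loss of N2, which forms the second bond to the inserted carbon C-g and regenerates the ketone. The closest known reaction type is the Lewis-acid-promoted homologation of cyclohexanones with diazoacetic esters to 2-alkoxycarbonylcycloheptanones (a Tiffeneau–Demjanov-type ring enlargement). The seven-membered ring is not closed by a cyclisation but arises by one-atom enlargement of the existing six-membered ring through this 1,2-shift. The migrating carbon C-f keeps its configuration (suprafacial shift with retention); the new centre C-g is not under kinetic control but, as a β-keto ester, should equilibrate through its enol to the ester trans to the methyl group, and it is rebuilt in step 13 in any case. Chemoselectivity for C-a rests on the other ketone being a conjugated cyclopentenone flanked by a quaternary carbon, which is much less electrophilic and less prone to enlargement. Regioselectivity rests on the α-substituents: the silyloxy group inductively disfavours positive charge build-up at C-b, whereas C-f is a secondary allylic carbon with good migratory aptitude. Low temperature and the absence of base should keep enolisation of 12 toward C-f slower than the addition.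

**Step 12**
Reactants: 15 β-keto ester
Product: 16 allyl (4S,5R,7R,8R,8aR)-7-(tert-butyldimethylsilyloxy)-5-[(dimethylamino)methyl]-8,8a-(isopropylidenedioxy)-1,1,4-trimethyl-2,6-dioxo-1,2,4,5,6,7,8,8a-octahydroazulene-5-carboxylate
Conditions: Me2N=CH2 I (Eschenmoser's salt), Et3N, CH2Cl2, rt
Reagents that add atoms: dimethyl(methylidene)ammonium iodide, C=[N+](C)C.[I-]
Why: Mannich reaction of the enolisable β-keto ester with a preformed iminium salt; C-g is by far the most acidic carbon, so the aminomethyl group enters there only. The configuration of the new quaternary centre is irrelevant (drawn anti to the methyl group).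

**Step 13**
Reactants: 16 Mannich base; 17 4-hydroxy-5,6-dimethyl-2H-pyran-2-one
Product: 20 TBS-protected acetonide hemiketal adduct, via amino keto acid 18 (not isolated), via methylene ketone 19 (not isolated)
Conditions: Pd(PPh3)4 (5 mol%), morpholine, THF, rt; then 17, 45 °C
Reagents that add atoms: none
Why: Zerovalent palladium ionises the allyl ester and morpholine traps the allyl fragment; the β-amino β-keto acid then loses CO2 and dimethylamine (decarboxylative Mannich elimination) to give the α-methylene ketone. The acidic hydroxypyranone captures it by Michael addition and hemiketalisation, as 4-hydroxycoumarins do with enones. C-g is protonated and the hemiketal closes under equilibrium control, which should favour the trans-fused ring with the methyl and CH2 arms trans and the hydroxyl axial.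

**Step 14**
Reactants: 20 acetonide
Product: 21 diol (C-c secondary carbinol cis to the C-d tertiary hydroxyl; TBS ether at C-b retained)
Conditions: AcOH/H2O (4:1), 45 °C
Reagents that add atoms: none
Why: Acid hydrolysis of the isopropylidene ketal; a hindered secondary TBS ether is far more stable to aqueous acetic acid, and the cyclic hemiketal simply re-closes.

**Step 15**
Reactants: 21 diol
Product: 22 TBS ether of the target (C-c ketone in place)
Conditions: Dess–Martin periodinane, NaHCO3, CH2Cl2, 0 °C to rt
Reagents that add atoms: none
Why: Dess–Martin oxidation of the only secondary alcohol; the tertiary C-d hydroxyl and the hemiketal hydroxyl cannot be oxidised, and buffering limits glycol cleavage and epimerisation at C-b.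

**Step 16**
Reactants: 22 TBS ether
Product: 23 CNP0525404.1 (target)
Conditions: HF·pyridine, pyridine, THF, 0 °C to rt
Reagents that add atoms: none
Why: Fluoride cleavage of the α-keto silyl ether under buffered, non-basic conditions avoids α-ketol shift and epimerisation at C-b; C-g and C-a stay under thermodynamic control.

## Compound list

1 | 2,2-dimethylcyclopentane-1,3-dione | CC1(C)C(=O)CCC1=O | starting material
2 | 2,2-dimethylcyclopent-4-ene-1,3-dione | CC1(C)C(=O)C=CC1=O | intermediate
3 | propanal | CCC=O | starting material
4 | (2S)-2-[(1R)-3,3-dimethyl-2,4-dioxocyclopentyl]propanal | O=C[C@@H](C)[C@H]1CC(=O)C(C)(C)C1=O | intermediate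
5 | (tert-butyldimethylsilyloxy)acetaldehyde | O=CCO[Si](C)(C)C(C)(C)C | starting material
6 | (2S,3S,4S)-2-(tert-butyldimethylsilyloxy)-4-[(1R)-3,3-dimethyl-2,4-dioxocyclopentyl]-3-hydroxypentanal | O=C[C@@H](O[Si](C)(C)C(C)(C)C)[C@@H](O)[C@@H](C)[C@H]1CC(=O)C(C)(C)C1=O | intermediate
7 | (2S,3S,4S)-2-(tert-butyldimethylsilyloxy)-4-[(1R)-3,3-dimethyl-2,4-dioxocyclopentyl]-3-(triethylsilyloxy)pentanal | O=C[C@@H](O[Si](C)(C)C(C)(C)C)[C@@H](O[Si](CC)(CC)CC)[C@@H](C)[C@H]1CC(=O)C(C)(C)C1=O | intermediate
8 | (3aR,4S,5S,6R,7R,7aR)-6-(tert-butyldimethylsilyloxy)-7,7a-dihydroxy-1,1,4-trimethyl-5-(triethylsilyloxy)octahydro-2H-inden-2-one (cis-fused, cis-diol) | C[C@@H]1[C@H](O[Si](CC)(CC)CC)[C@H](O[Si](C)(C)C(C)(C)C)[C@@H](O)[C@@]2(O)[C@@H]1CC(=O)C2(C)C | intermediate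
9 | (3aR,4S,5S,6R,7R,7aR)-6-(tert-butyldimethylsilyloxy)-7,7a-(isopropylidenedioxy)-1,1,4-trimethyl-5-(triethylsilyloxy)octahydro-2H-inden-2-one | C[C@@H]1[C@H](O[Si](CC)(CC)CC)[C@H](O[Si](C)(C)C(C)(C)C)[C@H]2OC(C)(C)O[C@@]23[C@@H]1CC(=O)C3(C)C | intermediate
10 | (4S,5S,6R,7R,7aR)-6-(tert-butyldimethylsilyloxy)-7,7a-(isopropylidenedioxy)-1,1,4-trimethyl-5-(triethylsilyloxy)-1,4,5,6,7,7a-hexahydro-2H-inden-2-one | C[C@@H]1[C@H](O[Si](CC)(CC)CC)[C@H](O[Si](C)(C)C(C)(C)C)[C@H]2OC(C)(C)O[C@@]23C1=CC(=O)C3(C)C | intermediate
11 | (4S,5S,6S,7R,7aR)-6-(tert-butyldimethylsilyloxy)-5-hydroxy-7,7a-(isopropylidenedioxy)-1,1,4-trimethyl-1,4,5,6,7,7a-hexahydro-2H-inden-2-one | C[C@@H]1[C@H](O)[C@H](O[Si](C)(C)C(C)(C)C)[C@H]2OC(C)(C)O[C@@]23C1=CC(=O)C3(C)C | intermediate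
12 | (4S,6R,7R,7aR)-6-(tert-butyldimethylsilyloxy)-7,7a-(isopropylidenedioxy)-1,1,4-trimethyl-4,6,7,7a-tetrahydro-1H-indene-2,5-dione | C[C@@H]1C(=O)[C@H](O[Si](C)(C)C(C)(C)C)[C@H]2OC(C)(C)O[C@@]23C1=CC(=O)C3(C)C | intermediate
13 | allyl bromoacetate | BrCC(=O)OCC=C | starting material
14 | allyl diazoacetate | C=CCOC(=O)C=[N+]=[N-] | intermediate
15 | allyl (4R,5R,7R,8R,8aR)-7-(tert-butyldimethylsilyloxy)-8,8a-(isopropylidenedioxy)-1,1,4-trimethyl-2,6-dioxo-1,2,4,5,6,7,8,8a-octahydroazulene-5-carboxylate | C[C@@H]1[C@@H](C(=O)OCC=C)C(=O)[C@H](O[Si](C)(C)C(C)(C)C)[C@H]2OC(C)(C)O[C@@]23C1=CC(=O)C3(C)C | intermediate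
16 | allyl (4S,5R,7R,8R,8aR)-7-(tert-butyldimethylsilyloxy)-5-[(dimethylamino)methyl]-8,8a-(isopropylidenedioxy)-1,1,4-trimethyl-2,6-dioxo-1,2,4,5,6,7,8,8a-octahydroazulene-5-carboxylate | C[C@@H]1[C@](CN(C)C)(C(=O)OCC=C)C(=O)[C@H](O[Si](C)(C)C(C)(C)C)[C@H]2OC(C)(C)O[C@@]23C1=CC(=O)C3(C)C | intermediate
17 | 4-hydroxy-5,6-dimethyl-2H-pyran-2-one | Cc1oc(=O)cc(O)c1C | starting material
18 | (4S,5R,7R,8R,8aR)-7-(tert-butyldimethylsilyloxy)-5-[(dimethylamino)methyl]-8,8a-(isopropylidenedioxy)-1,1,4-trimethyl-2,6-dioxo-1,2,4,5,6,7,8,8a-octahydroazulene-5-carboxylic acid | C[C@@H]1[C@](CN(C)C)(C(=O)O)C(=O)[C@H](O[Si](C)(C)C(C)(C)C)[C@H]2OC(C)(C)O[C@@]23C1=CC(=O)C3(C)C | intermediate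
19 | (4S,7R,8R,8aR)-7-(tert-butyldimethylsilyloxy)-8,8a-(isopropylidenedioxy)-1,1,4-trimethyl-5-methylidene-4,5,7,8-tetrahydroazulene-2,6(1H,8aH)-dione | C[C@@H]1C(=C)C(=O)[C@H](O[Si](C)(C)C(C)(C)C)[C@H]2OC(C)(C)O[C@@]23C1=CC(=O)C3(C)C | intermediate
20 | tetracyclic hemiketal: 23 with a TBS ether on the C-b hydroxyl, the C-c ketone replaced by a carbinol oxygen cis to the C-d oxygen, and these two oxygens joined as an isopropylidene ketal | Cc1oc(=O)c2c(c1C)O[C@]1(O)[C@H](O[Si](C)(C)C(C)(C)C)[C@H]3OC(C)(C)O[C@@]34C(=CC(=O)C4(C)C)[C@H](C)[C@H]1C2 | intermediate
21 | diol: 20 without the isopropylidene group (C-c hydroxyl cis to C-d hydroxyl, TBS ether at C-b) | Cc1oc(=O)c2c(c1C)O[C@]1(O)[C@H](O[Si](C)(C)C(C)(C)C)[C@@H](O)[C@@]3(O)C(=CC(=O)C3(C)C)[C@H](C)[C@H]1C2 | intermediate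
22 | TBS ether of 23 at the C-b hydroxyl | Cc1oc(=O)c2c(c1C)O[C@]1(O)[C@H](O[Si](C)(C)C(C)(C)C)C(=O)[C@@]3(O)C(=CC(=O)C3(C)C)[C@H](C)[C@H]1C2 | intermediate
23 | CNP0525404.1: pyranone-fused dihydropyran hemiketal on the 5,7-bicyclic hydroxy diketone | Cc1oc(=O)c2c(c1C)O[C@]1(O)[C@H](O)C(=O)[C@@]3(O)C(=CC(=O)C3(C)C)[C@H](C)[C@H]1C2 | target

## Step count and least certain steps

Total step count: 16. Longest linear sequence: 15 steps (steps 1–9 and 11–16; step 10 prepares the diazo ester 14).

**Step 11 (key step).** The most likely failure is Lewis-acid-induced enolisation of 12 toward C-f, since that hydrogen is vinylogously activated; this would move the double bond into conjugation with the C-a carbonyl or epimerise C-f before the slow addition to a ketone flanked by two branched carbons can occur. Partial migration of C-b is the second concern. The fallback runs the homologation before the enone is installed. It sets out from 9: buffered HF·pyridine should give the saturated alcohol F1, and Dess–Martin oxidation the saturated diketone F2, in which the C-f hydrogen is an ordinary ketone α-hydrogen and the remaining cyclopentanone is much less prone to diazo ester insertion than the cyclohexanone. BF3·OEt2 with 14 should then give the saturated ring-enlarged keto ester F3. Dehydrogenation of its cyclopentanone through the dianion (LiN(iPr)2, 2.2 equiv, then N-tert-butylbenzenesulfinimidoyl chloride) comes back to the route at 15.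

**Step 2.** The secondary amine catalyst may be consumed by conjugate addition to the very electrophilic enedione, and the configuration at the ring carbon C-e, which later dictates C-d, may erode through enolisation of the adjacent ketone. The fallback uses a stoichiometric auxiliary and sets out from 3: condensation with (S)-1-amino-2-(methoxymethyl)pyrrolidine gives the hydrazone F4. Deprotonation with LiN(iPr)2 and Michael addition to 2 should give the adduct hydrazone F5, and ozonolysis of the C=N bond at −78 °C comes back to the route at 4.

**Step 3.** Self-aldol of 5 may outrun the cross reaction, because 4 is a hindered acceptor whose Felkin–Anh preference opposes the catalyst; slow enamine formation from 4 could also epimerise C-f. The fallback sets out from 4: a Sn(OTf)2/chiral diamine-mediated Mukaiyama aldol with the silyl ketene thioacetal of S-ethyl (tert-butyldimethylsilyloxy)thioacetate should give the hydroxy thioester F6 (either carbinol epimer serves). Silylation with Et3SiOTf gives the bis-silyl thioester F7, and Fukuyama reduction (Et3SiH, Pd/C) comes back to the route at 7.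

**Step 5.** Electron transfer to the 1,3-diketone, reductive loss of the α-silyloxy group from the ketyl, or retro-aldol opening of the samarium alkoxide of the β-hydroxy ketone may compete with the cyclisation.

**Step 13.** The allylpalladium intermediate may allylate the pyranone, and the methylene ketone 19 may dimerise or lose the β-ketal oxygen before it is captured. The fallback separates the events and sets out from 15: aqueous formaldehyde with KHCO3 gives the hydroxymethyl keto ester F8, and Ac2O/pyridine gives the acetoxymethyl keto ester F9. Pd(OAc)2/PPh3 in MeCN then effects decarboxylation–deacetoxylation to isolated 19, and 19 with 17 and catalytic Et3N comes back to the route at 20.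

**Step 14.** Partial loss of the silyl ether during ketal hydrolysis would erase the distinction between the two secondary hydroxyls. The fallback gives up that distinction on purpose and sets out from 20: TFA/H2O (9:1) removes both groups to give the tetraol F10. Bu2SnO forms the stannylene acetal of the cis-1,2-diol, and bromine oxidises its secondary carbon (C-c) to the ketone, which comes back to the route at 23.

## Further compounds

F1 | step 11 | (3aR,4S,5S,6S,7R,7aR)-6-(tert-butyldimethylsilyloxy)-5-hydroxy-7,7a-(isopropylidenedioxy)-1,1,4-trimethyloctahydro-2H-inden-2-one | C[C@@H]1[C@H](O)[C@H](O[Si](C)(C)C(C)(C)C)[C@H]2OC(C)(C)O[C@@]23[C@@H]1CC(=O)C3(C)C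
F2 | step 11 | saturated diketone: 12 with the ring-fusion double bond hydrogenated (cis-fused) | C[C@@H]1C(=O)[C@H](O[Si](C)(C)C(C)(C)C)[C@H]2OC(C)(C)O[C@@]23[C@@H]1CC(=O)C3(C)C
F3 | step 11 | saturated ring-enlarged allyl keto ester: 15 with the ring-fusion double bond hydrogenated (cis-fused) | C[C@@H]1[C@@H](C(=O)OCC=C)C(=O)[C@H](O[Si](C)(C)C(C)(C)C)[C@H]2OC(C)(C)O[C@@]23[C@@H]1CC(=O)C3(C)C
F4 | step 2 | propanal (S)-1-amino-2-(methoxymethyl)pyrrolidine hydrazone | CC/C=N/N1CCC[C@H]1COC
F5 | step 2 | hydrazone of 4 with (S)-1-amino-2-(methoxymethyl)pyrrolidine | COC[C@@H]1CCCN1/N=C/[C@@H](C)[C@H]1CC(=O)C(C)(C)C1=O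
F6 | step 3 | S-ethyl (2S,3S,4S)-2-(tert-butyldimethylsilyloxy)-4-[(1R)-3,3-dimethyl-2,4-dioxocyclopentyl]-3-hydroxypentanethioate | CCSC(=O)[C@@H](O[Si](C)(C)C(C)(C)C)[C@@H](O)[C@@H](C)[C@H]1CC(=O)C(C)(C)C1=O
F7 | step 3 | S-ethyl (2S,3S,4S)-2-(tert-butyldimethylsilyloxy)-4-[(1R)-3,3-dimethyl-2,4-dioxocyclopentyl]-3-(triethylsilyloxy)pentanethioate | CCSC(=O)[C@@H](O[Si](C)(C)C(C)(C)C)[C@@H](O[Si](CC)(CC)CC)[C@@H](C)[C@H]1CC(=O)C(C)(C)C1=O
F8 | step 13 | 15 bearing a hydroxymethyl group on the ester-bearing carbon | C[C@@H]1[C@](CO)(C(=O)OCC=C)C(=O)[C@H](O[Si](C)(C)C(C)(C)C)[C@H]2OC(C)(C)O[C@@]23C1=CC(=O)C3(C)C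
F9 | step 13 | 15 bearing an acetoxymethyl group on the ester-bearing carbon | C[C@@H]1[C@](COC(C)=O)(C(=O)OCC=C)C(=O)[C@H](O[Si](C)(C)C(C)(C)C)[C@H]2OC(C)(C)O[C@@]23C1=CC(=O)C3(C)C
F10 | step 14 | tetraol: 21 without the silyl group | Cc1oc(=O)c2c(c1C)O[C@]1(O)[C@H](O)[C@@H](O)[C@@]3(O)C(=CC(=O)C3(C)C)[C@H](C)[C@H]1C2
A1 | alternative 1 | bicyclo[5.3.0]decadienone ketal | C[C@@H]1CC2(OCCO2)CC=C3C1=CC(=O)C3(C)C
A2 | alternative 1 | allene-yne ketal precursor | C#C[C@H](C)CC1(OCCO1)CC=C=C(C)C
A3 | alternative 2 | oxa-bridged cyclopenta-fused cycloheptenone cycloadduct | C[C@H]1[C@@H]2C[C@H](O[Si](C)(C)C(C)(C)C)C(C)(C)[C@@]23C=CC(=O)[C@]1(CO[Si](C)(C)C(C)(C)C)O3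
A4 | alternative 2 | 6-acetoxypyran-3-one with tethered (E)-propenyl group (acetal and C-2 configurations immaterial) | CC(=O)OC1(C(C)(C)[C@@H](O[Si](C)(C)C(C)(C)C)C/C=C/C)C=CC(=O)C(CO[Si](C)(C)C(C)(C)C)O1
A5 | alternative 3 | dichlorocyclobutanone fused to the diquinane | C[C@@H]1[C@@H]2C(=O)C(Cl)(Cl)[C@]2(O[Si](C)(C)C)[C@@]3(O[Si](C)(C)C)C1=CC(=O)C3(C)C
A6 | alternative 3 | diquinane trimethylsilyl enol ether | C[C@@H]1C=C(O[Si](C)(C)C)[C@@]2(O[Si](C)(C)C)C1=CC(=O)C2(C)C
A7 | alternative 3 | dichloroketene | ClC(Cl)=C=O
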